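**Assumptions.** The target SMILES has no stereodescriptors and no stereocentre. The 8,8''-biaryl axis is not configurationally defined, so the product is the achiral or rapidly racemising biaryl. C-8 is taken to be the kinetically preferred site for electrophilic iodination of a 5,7-dihydroxyflavone (Step 3).

## Retrosynthetic overview
1. The target comes from hydrogenolysis of the 4',4'''-di-O-benzyl 7-methyl ether.
2. The 7-OMe/7''-OH pair comes from hydride opening of a 7,7''-O-CH2-O bridge (a dibenzodioxepine). The methylene acetal is a latent methyl ether and desymmetrises the two identical halves.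
3. The dioxepine comes from an intramolecular Ni(0) reductive C8–C8'' coupling of a methylene-tethered bis(8-iodoflavone) (the new step).
4. The tethered bis-iodide comes from 8-iodo-4'-O-benzylapigenin and CH2Br2. That iodide comes from chalcone formation from phloroacetophenone and 4-benzyloxybenzaldehyde, then I2/DMSO cyclisation.
5. Ring order: the two chromone rings first (Steps 1–2), then the tether, then the biaryl bond closing the 7-membered dioxepine (Steps 4–5), then ring opening (Step 6).

## Route

**Step 1**
Reactants: 1 (2',4',6'-trihydroxyacetophenone); 2 (4-benzyloxybenzaldehyde)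
Product: 3, (E)-4-benzyloxy-2',4',6'-trihydroxychalcone
Conditions: KOH, EtOH/H2O, rt, 72 h; then HCl
Reagents that add atoms: none
Why: Claisen–Schmidt aldol condensation. The trans enone forms under thermodynamic control and there is no stereocentre.

**Step 2**
Reactants: 3
Product: 4, 4'-O-benzylapigenin (5,7-dihydroxy-2-(4-benzyloxyphenyl)chromen-4-one)
Conditions: I2 (0.2 equiv), DMSO, 120 °C, 3 h
Reagents that add atoms: none
Why: Oxidative cyclisation of a 2'-hydroxychalcone (oxa-Michael addition, then I2/DMSO dehydrogenation) gives the flavone. The benzyl ether is tolerated with catalytic I2 at this temperature.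

**Step 3**
Reactants: 4; 5 (N-iodosuccinimide)
Product: 6, 8-iodo-4'-O-benzylapigenin
Conditions: NIS (1.05 equiv), MeCN, 0 °C → rt, dark, 2 h
Reagents that add atoms: N-iodosuccinimide, O=C1CCC(=O)N1I (adds I)
Why: Electrophilic aromatic iodination of the phloroglucinol-type A ring, ortho to the 7-OH, at C-8. The B ring is deactivated. Any 6-iodo isomer is removed by chromatography.

**Step 4**
Reactants: 6 (2.0 equiv); 7 (dibromomethane, 0.55 equiv)
Product: 8, bis(8-iodo-5-hydroxy-4'-benzyloxyflavon-7-yl) formal (7-O-CH2-O-7'' bridged)
Conditions: CH2Br2, K2CO3, DMF, 60 °C, 12 h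
Reagents that add atoms: dibromomethane, BrCBr (adds CH2)
Why: Double Williamson-type alkylation through the more acidic 7-OH; the 5-OH stays chelated to the C4 carbonyl and unreacted. The second phenoxide traps the very reactive ArOCH2Br, forming the formal.

**Step 5**
Reactants: 8
Product: 9, 7,7''-O-methylene-bridged 4',4'''-di-O-benzyl-cupressuflavone (dibenzo[d,f][1,3]dioxepine, C8–C8'' bond formed)
Conditions: Ni(cod)2 (1.5 equiv), 2,2'-bipyridine (1.5 equiv), cod (1.5 equiv), DMF (0.004 M, slow addition), 60 °C, 12 h
Reagents that add atoms: none
Why: Proposed new method: the O-CH2-O tether pre-organises the two 8-iodochromones so that a Ni(bpy) oxidative-addition/reductive-elimination sequence closes a 7-membered ring. This avoids the high intermolecular barrier of forming a tetra-ortho-oxygenated biaryl. The closest known reaction type is the Semmelhack-type intramolecular Ni(0) Ullmann coupling of tethered aryl halides, which has not been shown on 8-iodoflavones with a formaldehyde-acetal tether. The twisted 7-membered ring accommodates the flanking O1 and O7 substituents, and no stereocentre is created.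

**Step 6**
Reactants: 9
Product: 10, 4',4'''-di-O-benzyl-cupressuflavone 7-methyl ether
Conditions: LiBHEt3 (1 M in THF, 8 equiv), THF, 0 → 65 °C, 12 h; then NH4Cl(aq)
Reagents that add atoms: none (hydride adds H only)
Why: Lithium-assisted hydride displacement at the acetal carbon, with a 7-aryloxide (a vinylogous-carboxylate leaving group) departing, converts one ArO-CH2-OAr' into ArOCH3 plus ArO–. This is the known reductive-opening reaction type for acetals. The two halves are identical, so only one product forms. The 5-O– anions protect the chromone carbonyls from reduction, and benzyl ethers are inert.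

**Step 7**
Reactants: 10
Product: 11, Cupressuflavone-7-methyl ether (target)
Conditions: H2 (1 atm), 10% Pd/C, THF/MeOH 1:1, rt, 3 h
Reagents that add atoms: none (hydrogen only)
Why: Hydrogenolysis removes both benzyl ethers. The flavone C2=C3 bonds, the aryl methyl ether and the biaryl bond survive brief exposure. No stereocentre is created or affected.

## Compound list
1 | 2',4',6'-trihydroxyacetophenone | CC(=O)c1c(O)cc(O)cc1O | starting material
2 | 4-(benzyloxy)benzaldehyde | O=Cc1ccc(OCc2ccccc2)cc1 | starting material
3 | (E)-4-benzyloxy-2',4',6'-trihydroxychalcone | O=C(/C=C/c1ccc(OCc2ccccc2)cc1)c1c(O)cc(O)cc1O | intermediate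
4 | 4'-O-benzylapigenin | O=c1cc(-c2ccc(OCc3ccccc3)cc2)oc2cc(O)cc(O)c12 | intermediate
5 | N-iodosuccinimide | O=C1CCC(=O)N1I | starting material (reagent)
6 | 8-iodo-4'-O-benzylapigenin | O=c1cc(-c2ccc(OCc3ccccc3)cc2)oc2c(I)c(O)cc(O)c12 | intermediate
7 | dibromomethane | BrCBr | starting material (reagent)
8 | methylene-tethered bis(8-iodo-4'-O-benzylapigenin) 7,7''-formal | O=c1cc(-c2ccc(OCc3ccccc3)cc2)oc2c(I)c(OCOc3cc(O)c4c(=O)cc(-c5ccc(OCc6ccccc6)cc5)oc4c3I)cc(O)c12 | intermediate
9 | dioxepine-bridged 4',4'''-di-O-benzylcupressuflavone | O=c1cc(-c2ccc(OCc3ccccc3)cc2)oc2c1c(O)cc3OCOc4cc(O)c5c(=O)cc(-c6ccc(OCc7ccccc7)cc6)oc5c4-c23 | intermediate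
10 | 4',4'''-di-O-benzylcupressuflavone 7-methyl ether | COc1cc(O)c2c(=O)cc(-c3ccc(OCc4ccccc4)cc3)oc2c1-c1c(O)cc(O)c2c(=O)cc(-c3ccc(OCc4ccccc4)cc3)oc12 | intermediate
11 | Cupressuflavone-7-methyl ether | COc1cc(O)c2c(=O)cc(-c3ccc(O)cc3)oc2c1-c1c(O)cc(O)c2c(=O)cc(-c3ccc(O)cc3)oc12 | target

**Total steps:** 7. **Longest linear sequence:** 7 (Steps 1–7, all on one chain; Step 4 uses 2 equiv of 6).

## Three steps most likely to fail
1. **Step 5 (new Ni-mediated tethered coupling).** The free 5-OH may protonate the aryl–Ni species and give protodeiodination, or the hindered ring closure may stall.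
   - Fallback (known chemistry): drop the tether. Benzylate the 7-OH of 6, run a classical intermolecular Cu-bronze Ullmann homocoupling (DMF, 140 °C) of the 7-O-benzyl-8-iodo compound, and debenzylate to give the cupressuflavone diol. Then mono-7-methylate statistically with 1 equiv TMSCHN2 or MeI/NaHCO3 and separate the mono-ether.
2. **Step 6 (hydride opening of the diaryl formal).** The aryloxide may be too poor a leaving group, or the flavone may be attacked by hydride.
   - Fallback: hydrolyse the formal with BCl3 (or aqueous acid), hydrogenolyse to cupressuflavone, and then mono-methylate statistically as above. This replaces the desymmetrising reduction with statistical alkylation.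
3. **Step 3 (C-8 versus C-6 iodination).** Formation of the 6-iodo isomer would lead to the wrong regioisomeric biflavone.
   - Fallback: diiodinate 4 with 2.2 equiv NIS to give the 6,8-diiodide, then remove the more labile C-6 iodine selectively with Na2S2O4, by analogy with 6,8-dihalo-5,7-dihydroxyflavonoids. This rests on the assumption that this selectivity transfers to this substrate.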